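Ring numbering: C1 (CH bearing the acyl chain), C2 (CH–veratryl), C3=C4, C5H2, C6 (CH–guaiacyl); veratryl = 3,4-dimethoxyphenyl, guaiacyl = 4-hydroxy-3-methoxyphenyl.
Cuts: (a) the bond between the central diketone carbon and the feruloyl carbonyl, which leaves a C1 methyl ketone and a feruloyl donor; (b) ring bond C1–C2, by retro-Claisen reconnection of the C1 carboxyl oxygen to C4.
Enabling feature: O=C–C1–C2–C3=C4 is a γ,δ-unsaturated carbonyl array, and C4 is linked back to C1 by the two-carbon bridge C5–C6. Cut (b) therefore unfolds the cyclohexene into a six-membered lactone with the guaiacyl ring at its C4 and an (E)-veratrylvinyl group at its C6.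
Forward order: the dihydropyranone ring is closed by metathesis, the guaiacyl ring is added at lactone C4, and the oxacycle is traded for the cyclohexene in the sigmatropic step. The carboxyl group then becomes a methyl ketone, the feruloyl chain is joined by enolate acylation, and the two MOM groups are removed last.
Stereochemistry: a catalytic asymmetric allylboration sets one carbinol centre (R). It steers the aryl addition to the opposite ring face (future C6, S) and is itself relayed to C2 (R) in the [3,3] shift. C1, the only acidic ring centre, is equilibrated to the all-equatorial R configuration, and both E alkenes are bought.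

Key step: step 7

Remark: the 1,3-diketone is written as the chelated Z-enol of the target SMILES; keto and enol forms interconvert freely, so no step has to control this geometry.

Step 1
Reactants: 1 (E)-3,4-dimethoxycinnamaldehyde; 2 allylboronic acid pinacol ester
Product: 4 (R,E)-1-(3,4-dimethoxyphenyl)hexa-1,5-dien-3-ol, via pinacol borate ester of the carbinol 3 (not isolated)
Conditions: (R)-3,3'-bis(2,4,6-triisopropylphenyl)-1,1'-binaphthyl-2,2'-diyl hydrogen phosphate (5 mol %), toluene, −30 °C; aqueous work-up
Reagents that add atoms: none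
Why: Chiral-phosphoric-acid-catalysed asymmetric allylboration, in which the acid hydrogen-bonds to a boronate oxygen and the formyl hydrogen of a closed Zimmerman–Traxler chair, so that by analogy with other aryl and alkenyl aldehydes the (R)-catalyst should give the R carbinol by pure 1,2-addition (sense to be confirmed through the Mosher esters, the antipodal acid being equally available).

Step 2
Reactants: 4 (R,E)-1-(3,4-dimethoxyphenyl)hexa-1,5-dien-3-ol; 5 acryloyl chloride
Product: 6 (R,E)-1-(3,4-dimethoxyphenyl)hexa-1,5-dien-3-yl acrylate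
Conditions: Et3N, CH2Cl2, 0 °C
Reagents that add atoms: none
Why: Routine O-acylation of a secondary alcohol with an acid chloride, the amine keeping the medium non-acidic so that the ionisation-prone dimethoxycinnamyl-type carbinol keeps its configuration.

Step 3
Reactants: 6 (R,E)-1-(3,4-dimethoxyphenyl)hexa-1,5-dien-3-yl acrylate
Product: 7 (R)-6-[(E)-3,4-dimethoxystyryl]-5,6-dihydro-2H-pyran-2-one
Conditions: first-generation Grubbs catalyst RuCl2(=CHPh)(PCy3)2 (10 mol %), CH2Cl2 (0.005 M), reflux
Reagents that add atoms: none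
Why: Ring-closing metathesis of the two monosubstituted alkenes closes the six-membered enoate ring, as is well established for 6-styryl dihydropyranones, and the less active first-generation catalyst should leave the 1,2-disubstituted styryl alkene and the stereocentre untouched.

Step 4
Reactants: 8 4-bromo-2-methoxyphenol
Product: 9 4-bromo-2-methoxy-1-(methoxymethoxy)benzene
Conditions: MOMCl, i-Pr2NEt, CH2Cl2, 0 °C to rt
Reagents that add atoms: chloromethyl methyl ether (MOMCl), COCCl
Why: Williamson-type MOM ether formation on the phenol installs a group that withstands the organolithium, Grignard, amide-base and alkoxide conditions used later.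

Step 5
Reactants: 9 4-bromo-2-methoxy-1-(methoxymethoxy)benzene
Product: 12 3-methoxy-4-(methoxymethoxy)phenylboronic acid, via aryllithium 10 (not isolated), via lithium aryl(triisopropoxy)borate 11 (not isolated)
Conditions: n-BuLi, THF, −78 °C; B(Oi-Pr)3, −78 °C to rt; sat. aq. NH4Cl
Reagents that add atoms: triisopropyl borate, CC(C)OB(OC(C)C)OC(C)C; water, O
Why: Bromine–lithium exchange at low temperature outruns ortho-lithiation next to the MOM ether, and borate trapping followed by near-neutral hydrolysis is the standard route to an arylboronic acid.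

Step 6
Reactants: 7 (R)-6-[(E)-3,4-dimethoxystyryl]-5,6-dihydro-2H-pyran-2-one; 12 3-methoxy-4-(methoxymethoxy)phenylboronic acid
Product: 13 (4S,6R)-6-[(E)-3,4-dimethoxystyryl]-4-[3-methoxy-4-(methoxymethoxy)phenyl]tetrahydro-2H-pyran-2-one (trans)
Conditions: [Rh(OH)((S)-binap)]2 (2.5 mol %), dioxane/H2O 10:1, 40 °C
Reagents that add atoms: none
Why: Rhodium-catalysed conjugate arylation (Hayashi–Miyaura reaction) run without added base to spare the elimination-prone dihydropyranone, in which the aryl–rhodium species should add to C4 on the face opposite the pseudo-equatorial C6 styryl group while the (S)-ligand, which by the quadrant model for cyclic enoates also favours 4S, reinforces that bias as the matched partner, so the new centre is set trans to C6.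

Step 7
Reactants: 13 (4S,6R)-6-[(E)-3,4-dimethoxystyryl]-4-[3-methoxy-4-(methoxymethoxy)phenyl]tetrahydro-2H-pyran-2-one
Product: 16 (1S,2R,6S)-2-(3,4-dimethoxyphenyl)-6-[3-methoxy-4-(methoxymethoxy)phenyl]cyclohex-3-ene-1-carboxylic acid (all-cis), via silyl ketene acetal 14 (not isolated), via silyl ester 15 (not isolated)
Conditions: LiN(i-Pr)2, TBSCl, DMPU, THF, −78 °C to rt; toluene, trace Et3N, base-washed glass, 110 °C; AcOH, THF/H2O, rt
Reagents that add atoms: none
Why: Deprotonation at lactone C3 and O-silylation give the endocyclic silyl ketene acetal 14, whose C3=C2–O1–C6–C7=C8 array undergoes a concerted suprafacial [3,3] shift on heating in which C3 bonds to the veratryl-bearing styryl carbon C8 while the allylic O1–C6 bond breaks, and mild hydrolysis of silyl ester 15 frees acid 16. The closest known reaction is the Ireland–Claisen rearrangement of 6-alkenyl δ-valerolactone silyl ketene acetals to cyclohex-3-enecarboxylic acids. The cyclohexene (lactone atoms C3–C4–C5–C6=C7–C8) closes through a bicyclo[2.2.2]octane-like boat, the only geometry open to a ketene acetal whose α-carbon and carbinol carbon are bridged by the two atoms C4–C5, and the same constraint makes the new ring alkene cis. The veratryl carbon is set by transfer of the 6R carbinol chirality across one face of the E-styryl unit (giving 2R); the carboxyl carbon is set because the styryl group can reach only the lactone face on which it stands (giving 1S, cis to veratryl); and the 4S guaiacyl carbon is carried through unchanged, ending cis to the carboxyl group because it stood trans to the styryl group. The step needs O- rather than C-silylation and a rearrangement faster than ionisation of the electron-rich cinnamyl-type C–O bond, which the hard silyl chloride in a dipolar cosolvent, acid-free glass and solvent, and the placement of the 4-aryl group on the convex face of the boat are meant to secure. The configuration produced at C1 is of no consequence, since it is reset in step 10.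

Step 8
Reactants: 16 (1S,2R,6S)-2-(3,4-dimethoxyphenyl)-6-[3-methoxy-4-(methoxymethoxy)phenyl]cyclohex-3-ene-1-carboxylic acid
Product: 18 (1S,2R,6S)-N-methoxy-N-methyl-2-(3,4-dimethoxyphenyl)-6-[3-methoxy-4-(methoxymethoxy)phenyl]cyclohex-3-ene-1-carboxamide, via acid chloride 17 (not isolated)
Conditions: 1-chloro-N,N,2-trimethylpropenylamine, CH2Cl2, 0 °C; MeNHOMe·HCl, Et3N, 0 °C to rt
Reagents that add atoms: N,O-dimethylhydroxylamine hydrochloride, CNOC.Cl
Why: Neutral conversion of the hindered axial acid into its chloride with the α-chloroenamine followed by amine acylation (Weinreb amide formation) avoids free HCl and so spares the MOM ether, and any leakage of configuration at C1 through a ketene is harmless because that centre is reset in step 10.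

Step 9
Reactants: 18 (1S,2R,6S)-N-methoxy-N-methyl-2-(3,4-dimethoxyphenyl)-6-[3-methoxy-4-(methoxymethoxy)phenyl]cyclohex-3-ene-1-carboxamide
Product: 20 1-{(1S,2R,6S)-2-(3,4-dimethoxyphenyl)-6-[3-methoxy-4-(methoxymethoxy)phenyl]cyclohex-3-en-1-yl}ethan-1-one (all-cis), via chelated magnesium hemiaminal 19 (not isolated)
Conditions: MeMgBr, THF, 0 °C to rt; sat. aq. NH4Cl
Reagents that add atoms: methylmagnesium bromide, C[Mg]Br
Why: Weinreb ketone synthesis, in which the chelated tetrahedral magnesium adduct persists until the quench so that only one methyl group is delivered.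

Step 10
Reactants: 20 1-{(1S,2R,6S)-2-(3,4-dimethoxyphenyl)-6-[3-methoxy-4-(methoxymethoxy)phenyl]cyclohex-3-en-1-yl}ethan-1-one
Product: 21 1-{(1R,2R,6S)-2-(3,4-dimethoxyphenyl)-6-[3-methoxy-4-(methoxymethoxy)phenyl]cyclohex-3-en-1-yl}ethan-1-one (acetyl trans to both aryl groups)
Conditions: NaOMe (0.3 equiv), MeOH/THF, 50 °C
Reagents that add atoms: none
Why: Thermodynamic epimerisation through the enolate, since only C1 of the three ring stereocentres is acidic and moving the acetyl group from the axial site between two equatorial aryl groups to the equatorial site gives the all-equatorial half-chair, so the equilibrium should lie far on the side of 21.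

Step 11
Reactants: 22 (E)-ferulic acid
Product: 23 methoxymethyl (E)-3-[3-methoxy-4-(methoxymethoxy)phenyl]acrylate
Conditions: MOMCl (2.5 equiv), i-Pr2NEt, CH2Cl2, 0 °C to rt
Reagents that add atoms: chloromethyl methyl ether (MOMCl), COCCl
Why: Double alkylation of phenoxide and carboxylate with MOMCl is a routine protection that needs no selectivity.

Step 12
Reactants: 23 methoxymethyl (E)-3-[3-methoxy-4-(methoxymethoxy)phenyl]acrylate
Product: 25 (E)-3-[3-methoxy-4-(methoxymethoxy)phenyl]acrylic acid, via lithium carboxylate 24 (not isolated)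
Conditions: LiOH, THF/MeOH/H2O, rt; 1 M HCl, 0 °C, to pH 4
Reagents that add atoms: lithium hydroxide, [Li+].[OH-]
Why: Saponification cleaves only the ester-type MOM group, the aryl MOM acetal being inert to hydroxide, and brief cold acidification frees the acid.

Step 13
Reactants: 25 (E)-3-[3-methoxy-4-(methoxymethoxy)phenyl]acrylic acid
Product: 26 (E)-1-(1H-benzotriazol-1-yl)-3-[3-methoxy-4-(methoxymethoxy)phenyl]prop-2-en-1-one
Conditions: 1-(methylsulfonyl)-1H-benzotriazole, Et3N, THF, reflux
Reagents that add atoms: 1-(methylsulfonyl)-1H-benzotriazole, CS(=O)(=O)n1nnc2ccccc21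
Why: N-Acylbenzotriazole formation through the mixed carboxylic–sulfonic anhydride runs under basic conditions and gives a storable acyl donor without exposing the MOM ether to acid.

Step 14
Reactants: 21 1-{(1R,2R,6S)-2-(3,4-dimethoxyphenyl)-6-[3-methoxy-4-(methoxymethoxy)phenyl]cyclohex-3-en-1-yl}ethan-1-one; 26 (E)-1-(1H-benzotriazol-1-yl)-3-[3-methoxy-4-(methoxymethoxy)phenyl]prop-2-en-1-one
Product: 29 (2Z,4E)-1-{(1R,2R,6S)-2-(3,4-dimethoxyphenyl)-6-[3-methoxy-4-(methoxymethoxy)phenyl]cyclohex-3-en-1-yl}-3-hydroxy-5-[3-methoxy-4-(methoxymethoxy)phenyl]penta-2,4-dien-1-one, via methyl-side lithium enolate 27 (not isolated), via lithium diketonate 28 (not isolated)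
Conditions: LiN(SiMe3)2 (2.3 equiv), THF, −78 °C; 26, −78 to −40 °C; AcOH quench
Reagents that add atoms: none
Why: Crossed Claisen-type C-acylation of a ketone enolate with an N-acylbenzotriazole, in which the bulky amide removes a proton from the open methyl group rather than the shielded C1–H, the hard lithium enolate attacks the activated carbonyl rather than the cinnamoyl β-carbon at low temperature, the second equivalent of base takes up the acidic diketone proton so that no enolate is wasted, and C1 stays in its most stable configuration.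

Step 15
Reactants: 29 (2Z,4E)-1-{(1R,2R,6S)-2-(3,4-dimethoxyphenyl)-6-[3-methoxy-4-(methoxymethoxy)phenyl]cyclohex-3-en-1-yl}-3-hydroxy-5-[3-methoxy-4-(methoxymethoxy)phenyl]penta-2,4-dien-1-one
Product: 30 (2Z,4E)-1-[(1R,2R,6S)-2-(3,4-dimethoxyphenyl)-6-(4-hydroxy-3-methoxyphenyl)cyclohex-3-en-1-yl]-3-hydroxy-5-(4-hydroxy-3-methoxyphenyl)penta-2,4-dien-1-one (CNP0290899.1)
Conditions: HCl (1.25 M in MeOH), THF, 0 °C to rt
Reagents that add atoms: none
Why: Acid-catalysed acetal exchange removes both phenolic MOM groups under conditions in which curcuminoid enol-diketones, aryl methyl ethers and the isolated ring alkene are stable, and the only epimerisable centre, C1, already sits in its thermodynamic position.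

Compound list
1 | (E)-3,4-dimethoxycinnamaldehyde | COc1ccc(/C=C/C=O)cc1OC | starting material
2 | allylboronic acid pinacol ester | C=CCB1OC(C)(C)C(C)(C)O1 | starting material
3 | pinacol borate ester of carbinol 4 | C=CC[C@@H](OB1OC(C)(C)C(C)(C)O1)/C=C/c1ccc(OC)c(OC)c1 | intermediate
4 | (R,E)-1-(3,4-dimethoxyphenyl)hexa-1,5-dien-3-ol | C=CC[C@@H](O)/C=C/c1ccc(OC)c(OC)c1 | intermediate
5 | acryloyl chloride | C=CC(=O)Cl | starting material
6 | (R,E)-1-(3,4-dimethoxyphenyl)hexa-1,5-dien-3-yl acrylate | C=CC[C@@H](OC(=O)C=C)/C=C/c1ccc(OC)c(OC)c1 | intermediate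
7 | (R)-6-[(E)-3,4-dimethoxystyryl]-5,6-dihydro-2H-pyran-2-one | O=C1C=CC[C@H](/C=C/c2ccc(OC)c(OC)c2)O1 | intermediate
8 | 4-bromo-2-methoxyphenol | COc1cc(Br)ccc1O | starting material
9 | 4-bromo-2-methoxy-1-(methoxymethoxy)benzene | COCOc1ccc(Br)cc1OC | intermediate
10 | [3-methoxy-4-(methoxymethoxy)phenyl]lithium | COCOc1ccc([Li])cc1OC | intermediate
11 | lithium triisopropoxy[3-methoxy-4-(methoxymethoxy)phenyl]borate | [Li+].COCOc1ccc([B-](OC(C)C)(OC(C)C)OC(C)C)cc1OC | intermediate
12 | 3-methoxy-4-(methoxymethoxy)phenylboronic acid | COCOc1ccc(B(O)O)cc1OC | intermediate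
13 | (4S,6R)-6-[(E)-3,4-dimethoxystyryl]-4-[3-methoxy-4-(methoxymethoxy)phenyl]tetrahydro-2H-pyran-2-one | O=C1C[C@@H](c2ccc(OCOC)c(OC)c2)C[C@H](/C=C/c2ccc(OC)c(OC)c2)O1 | intermediate
14 | tert-butyldimethylsilyl ketene acetal of 13, (2R,4S)-6-silyloxy-3,4-dihydro-2H-pyran | CC(C)(C)[Si](C)(C)OC1=C[C@@H](c2ccc(OCOC)c(OC)c2)C[C@H](/C=C/c2ccc(OC)c(OC)c2)O1 | intermediate
15 | tert-butyldimethylsilyl ester of acid 16 | CC(C)(C)[Si](C)(C)OC(=O)[C@H]1[C@@H](c2ccc(OCOC)c(OC)c2)CC=C[C@H]1c1ccc(OC)c(OC)c1 | intermediate
16 | (1S,2R,6S)-2-(3,4-dimethoxyphenyl)-6-[3-methoxy-4-(methoxymethoxy)phenyl]cyclohex-3-ene-1-carboxylic acid (all-cis) | OC(=O)[C@H]1[C@@H](c2ccc(OCOC)c(OC)c2)CC=C[C@H]1c1ccc(OC)c(OC)c1 | intermediate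
17 | acid chloride of 16 | ClC(=O)[C@H]1[C@@H](c2ccc(OCOC)c(OC)c2)CC=C[C@H]1c1ccc(OC)c(OC)c1 | intermediate
18 | Weinreb amide of 16, (1S,2R,6S) | CON(C)C(=O)[C@H]1[C@@H](c2ccc(OCOC)c(OC)c2)CC=C[C@H]1c1ccc(OC)c(OC)c1 | intermediate
19 | bromomagnesium hemiaminal from 18 and MeMgBr | CON(C)C(C)(O[Mg]Br)[C@H]1[C@@H](c2ccc(OCOC)c(OC)c2)CC=C[C@H]1c1ccc(OC)c(OC)c1 | intermediate
20 | all-cis methyl ketone, (1S,2R,6S) | CC(=O)[C@H]1[C@@H](c2ccc(OCOC)c(OC)c2)CC=C[C@H]1c1ccc(OC)c(OC)c1 | intermediate
21 | all-trans methyl ketone, (1R,2R,6S) | CC(=O)[C@@H]1[C@@H](c2ccc(OCOC)c(OC)c2)CC=C[C@H]1c1ccc(OC)c(OC)c1 | intermediate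
22 | (E)-ferulic acid | COc1cc(/C=C/C(=O)O)ccc1O | starting material
23 | methoxymethyl (E)-3-[3-methoxy-4-(methoxymethoxy)phenyl]acrylate | COCOC(=O)/C=C/c1ccc(OCOC)c(OC)c1 | intermediate
24 | lithium (E)-3-[3-methoxy-4-(methoxymethoxy)phenyl]acrylate | [Li+].[O-]C(=O)/C=C/c1ccc(OCOC)c(OC)c1 | intermediate
25 | (E)-3-[3-methoxy-4-(methoxymethoxy)phenyl]acrylic acid | OC(=O)/C=C/c1ccc(OCOC)c(OC)c1 | intermediate
26 | O-MOM-feruloyl benzotriazole | COCOc1ccc(/C=C/C(=O)n2nnc3ccccc32)cc1OC | intermediate
27 | methyl-side lithium enolate of 21 | C=C(O[Li])[C@@H]1[C@@H](c2ccc(OCOC)c(OC)c2)CC=C[C@H]1c1ccc(OC)c(OC)c1 | intermediate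
28 | lithium diketonate of 29 | COCOc1ccc(/C=C/C(O[Li])=C/C(=O)[C@@H]2[C@@H](c3ccc(OCOC)c(OC)c3)CC=C[C@H]2c2ccc(OC)c(OC)c2)cc1OC | intermediate
29 | bis-MOM curcuminoid, (1R,2R,6S) | COCOc1ccc(/C=C/C(O)=C/C(=O)[C@@H]2[C@@H](c3ccc(OCOC)c(OC)c3)CC=C[C@H]2c2ccc(OC)c(OC)c2)cc1OC | intermediate
30 | CNP0290899.1, (1R,2R,6S) | COc1cc(/C=C/C(O)=C/C(=O)[C@@H]2[C@@H](c3ccc(O)c(OC)c3)CC=C[C@H]2c2ccc(OC)c(OC)c2)ccc1O | target

Total step count: 15. Longest linear sequence: 10 steps (1, 2, 3, 6, 7, 8, 9, 10, 14, 15).

Steps most likely to fail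

**Step 7.**
- The strained boat rearrangement needs prolonged heating. Ionisation of the electron-rich allylic C–O bond may overtake it, causing elimination or erosion of the chirality transfer, and C-silylation of the lactone enolate may compete.
- The fallback keeps the C1–C2 bond as a Claisen bond but makes it in an acyclic chair rearrangement that runs at or below room temperature. The ring is then closed at C3=C4 by metathesis. It sets out from 12 and comes back at 16.
- Acid 12 is added to commercial 5,6-dihydro-2H-pyran-2-one with [Rh(OH)((R)-binap)]2 to give (R)-4-[3-methoxy-4-(methoxymethoxy)phenyl]tetrahydro-2H-pyran-2-one F1. Reduction with i-Bu2AlH gives the lactol (4R)-4-aryltetrahydro-2H-pyran-2-ol F2. Wittig methylenation with Ph3P=CH2 gives (S)-3-[3-methoxy-4-(methoxymethoxy)phenyl]hex-5-en-1-ol F3. Oxidation with TEMPO/PhI(OAc)2 in aqueous MeCN gives (S)-3-[3-methoxy-4-(methoxymethoxy)phenyl]hex-5-enoic acid F4.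
- Corey–Bakshi–Shibata reduction of commercial (E)-4-(3,4-dimethoxyphenyl)but-3-en-2-one with the (R)-methyl oxazaborolidine and BH3·SMe2 gives (S,E)-4-(3,4-dimethoxyphenyl)but-3-en-2-ol F5. The S carbinol is required here because in the open chair the methyl group takes the outer position that hydrogen occupies in the lactone.
- Steglich esterification (DCC, DMAP) joins the two halves as the allylic ester F6. Enolisation with LiN(i-Pr)2 in THF/DMPU, silylation with TBSCl, warming to room temperature and an aqueous acetic acid work-up should give the syn Ireland–Claisen acid F7. In F7 the veratryl carbon is set by chirality transfer and the guaiacyl carbon is carried in from F4.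
- Ring-closing metathesis with the second-generation Grubbs catalyst RuCl2(=CHPh)(PCy3)(H2IMes) then closes the cyclohexene and returns 16. An imperfect syn preference affects only C1, which step 10 corrects.

**Step 6.**
- Insufficient facial selectivity, hydrolytic or eliminative opening of the unsaturated lactone, or protodeboronation of the electron-rich boronic acid may limit the step.
- The fallback sets the guaiacyl carbon on an open chain under pure ligand control and closes the lactone afterwards. It sets out from 4 and comes back at 13.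
- Cross-metathesis of 4 with methyl acrylate, using the second-generation Hoveyda–Grubbs catalyst RuCl2(=CH-C6H4-2-Oi-Pr)(H2IMes), gives methyl (2E,5R,6E)-7-(3,4-dimethoxyphenyl)-5-hydroxyhepta-2,6-dienoate F8.
- Rhodium/BINAP-catalysed addition of 12, with the ligand antipode that delivers the 3S centre, gives methyl (3S,5R,E)-7-(3,4-dimethoxyphenyl)-5-hydroxy-3-[3-methoxy-4-(methoxymethoxy)phenyl]hept-6-enoate F9.
- F9 should lactonise to 13 during the reaction or on brief warming in toluene with catalytic DBU.

**Step 14.**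
- O-acylation, conjugate addition to the cinnamoyl acceptor, or proton transfer that stalls the reaction may spoil the acylation.
- The fallback replaces acylation by aldol addition and oxidation. It sets out from 21 and comes back at 29.
- Commercial coniferaldehyde is protected with MOMCl/i-Pr2NEt as (E)-3-[3-methoxy-4-(methoxymethoxy)phenyl]prop-2-enal F10.
- The enolate generated from 21 with LiN(SiMe3)2 at −78 °C adds to F10 in 1,2-fashion to give the β-hydroxy ketone F11 as a mixture of carbinol epimers.
- Oxidation of F11 with 2-iodoxybenzoic acid in warm EtOAc gives 29.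

Further compounds
F1 | step 7 | (R)-4-[3-methoxy-4-(methoxymethoxy)phenyl]tetrahydro-2H-pyran-2-one | O=C1C[C@H](c2ccc(OCOC)c(OC)c2)CCO1
F2 | step 7 | (4R)-4-[3-methoxy-4-(methoxymethoxy)phenyl]tetrahydro-2H-pyran-2-ol (lactol, anomers) | OC1C[C@H](c2ccc(OCOC)c(OC)c2)CCO1
F3 | step 7 | (S)-3-[3-methoxy-4-(methoxymethoxy)phenyl]hex-5-en-1-ol | C=CC[C@H](c1ccc(OCOC)c(OC)c1)CCO
F4 | step 7 | (S)-3-[3-methoxy-4-(methoxymethoxy)phenyl]hex-5-enoic acid | C=CC[C@H](c1ccc(OCOC)c(OC)c1)CC(=O)O
F5 | step 7 | (S,E)-4-(3,4-dimethoxyphenyl)but-3-en-2-ol | C[C@H](O)/C=C/c1ccc(OC)c(OC)c1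
F6 | step 7 | (S,E)-4-(3,4-dimethoxyphenyl)but-3-en-2-yl (S)-3-[3-methoxy-4-(methoxymethoxy)phenyl]hex-5-enoate | C=CC[C@H](c1ccc(OCOC)c(OC)c1)CC(=O)O[C@@H](C)/C=C/c1ccc(OC)c(OC)c1
F7 | step 7 | syn Ireland–Claisen acid, (E)-3-(3,4-dimethoxyphenyl)-2-{1-[3-methoxy-4-(methoxymethoxy)phenyl]but-3-enyl}hex-4-enoic acid with the three centres as in 16 | OC(=O)[C@@H]([C@@H](c1ccc(OCOC)c(OC)c1)CC=C)[C@H](c1ccc(OC)c(OC)c1)/C=C/C
F8 | step 6 | methyl (2E,5R,6E)-7-(3,4-dimethoxyphenyl)-5-hydroxyhepta-2,6-dienoate | COC(=O)/C=C/C[C@@H](O)/C=C/c1ccc(OC)c(OC)c1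
F9 | step 6 | methyl (3S,5R,E)-7-(3,4-dimethoxyphenyl)-5-hydroxy-3-[3-methoxy-4-(methoxymethoxy)phenyl]hept-6-enoate | COC(=O)C[C@@H](c1ccc(OCOC)c(OC)c1)C[C@@H](O)/C=C/c1ccc(OC)c(OC)c1
F10 | step 14 | (E)-3-[3-methoxy-4-(methoxymethoxy)phenyl]prop-2-enal | COCOc1ccc(/C=C/C=O)cc1OC
F11 | step 14 | β-hydroxy ketone from 21 and F10 (carbinol epimers) | COCOc1ccc(/C=C/C(O)CC(=O)[C@@H]2[C@@H](c3ccc(OCOC)c(OC)c3)CC=C[C@H]2c2ccc(OC)c(OC)c2)cc1OC
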